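- Numbering: Ar–C7–C8–C9 is the 3-hydroxy-4-methoxybenzyl half and Ar'–C7'–C8'–C9' the 4-hydroxy-3-methoxybenzyl half; the target is (8R,8'R) with benzoates on O9 and O9'.
- Retrosynthetic cuts, in order: the two O-benzyl and two benzoyl C–O bonds; the lactol bond C9'–O9 together with C8'–C9' (one carbon from CO); C7–C8 (benzylation of an auxiliary-bound dienolate); C7'=C8' (Wittig).
- Enabling feature: C9' sits on the stereocentre C8' and is 1,4 to O9. Rhodium held on the free C9 hydroxyl of a C8'=C7' styrenyl homoallylic alcohol can therefore place CO on C8', and the aldehyde closes on O9 to the five-membered lactol ring O9–C9–C8–C8'–C9'.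
- Forward: O-benzylvanillin → (E)-4-arylbut-3-enoic acid → N-acyl oxazolidinone → alpha-benzylation with the O-benzylisovanillyl bromide → LiBH4 → homoallylic alcohol → directed hydroformylation to the lactol (the only ring, opened again in the next step) → diol → dibenzoate → hydrogenolysis.
- Stereochemistry: C8 comes from (R)-4-benzyloxazolidin-2-one (facial control in the enolate alkylation). C8' is set trans to C8 in the chelated hydrometalation and is secured by base equilibration alpha to the masked aldehyde before reduction.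

Key step: step 7

Remark: the benzyl ethers of isovanillin and vanillin (1 and 4) are taken as purchased. In the enzymatic fallback to step 5 the lipase is assumed to give the (R)-monoacetate; should acylation show the opposite sense, hydrolysis of the diacetate with the same enzyme would give the (R)-compound.

**Route**

Step 1
Reactants: 1 3-benzyloxy-4-methoxybenzaldehyde
Product: 2 (3-benzyloxy-4-methoxyphenyl)methanol
Conditions: NaBH4, MeOH, 0 °C
Reagents that add atoms: none
Why: Borohydride reduction of an aromatic aldehyde to the benzylic alcohol is chemoselective and leaves the aryl benzyl and methyl ethers untouched.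

Step 2
Reactants: 2 (3-benzyloxy-4-methoxyphenyl)methanol
Product: 3 3-benzyloxy-4-methoxybenzyl bromide
Conditions: PBr3, Et2O, 0 °C
Reagents that add atoms: phosphorus tribromide, BrP(Br)Br
Why: PBr3 converts the electron-rich benzylic alcohol into its bromide by SN2 displacement on the intermediate phosphite ester, giving the electrophile that later forms C7–C8.

Step 3
Reactants: 4 4-benzyloxy-3-methoxybenzaldehyde; 5 (2-carboxyethyl)triphenylphosphonium bromide
Product: 7 (E)-4-(4-benzyloxy-3-methoxyphenyl)but-3-enoic acid, via carboxylate ylide 6 (not isolated)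
Conditions: NaN(SiMe3)2 (2.2 equiv), THF, −20 °C → rt; aq. HCl
Reagents that add atoms: none
Why: Wittig olefination with the ylide of a 2-carboxyethylphosphonium salt is the standard entry to 4-arylbut-3-enoic acids; the carboxylate-bearing ylide is expected to give the E-alkene with an aromatic aldehyde, and the styrene-conjugated position of the double bond is the stable one.

Step 4
Reactants: 7 (E)-4-(4-benzyloxy-3-methoxyphenyl)but-3-enoic acid
Product: 9 (R)-4-benzyl-3-[(E)-4-(4-benzyloxy-3-methoxyphenyl)but-3-enoyl]oxazolidin-2-one, via mixed pivalic anhydride 8 (not isolated)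
Conditions: PivCl, Et3N, THF, −20 °C; then (R)-4-benzyloxazolidin-2-one, LiCl, −20 °C → rt
Reagents that add atoms: (R)-4-benzyloxazolidin-2-one, O=C1N[C@H](Cc2ccccc2)CO1
Why: N-acylation of the oxazolidinone through the pivalic mixed anhydride with LiCl/Et3N activation is mild enough for a beta,gamma-unsaturated acid (no acid chloride, no strong base), so the alkene should neither migrate nor isomerise.

Step 5
Reactants: 9 (R)-4-benzyl-3-[(E)-4-(4-benzyloxy-3-methoxyphenyl)but-3-enoyl]oxazolidin-2-one; 3 3-benzyloxy-4-methoxybenzyl bromide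
Product: 11 (R)-4-benzyl-3-[(2R,3E)-2-(3-benzyloxy-4-methoxybenzyl)-4-(4-benzyloxy-3-methoxyphenyl)but-3-enoyl]oxazolidin-2-one, via sodium dienolate 10 (not isolated)
Conditions: NaN(SiMe3)2, THF, −78 °C; then 3, −78 → −40 °C
Reagents that add atoms: none
Why: Evans asymmetric alkylation: the chelated Z-dienolate reacts with the benzylic bromide at its alpha-carbon (the kinetic site of such dienolates) on the face away from the auxiliary's benzyl group, which with the (R)-auxiliary sets C8 as R, and allylic strain keeps the product from re-enolising.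

Step 6
Reactants: 11 (R)-4-benzyl-3-[(2R,3E)-2-(3-benzyloxy-4-methoxybenzyl)-4-(4-benzyloxy-3-methoxyphenyl)but-3-enoyl]oxazolidin-2-one
Product: 12 (R,E)-2-(3-benzyloxy-4-methoxybenzyl)-4-(4-benzyloxy-3-methoxyphenyl)but-3-en-1-ol
Conditions: LiBH4, MeOH (1 equiv), THF, 0 °C
Reagents that add atoms: none
Why: LiBH4 reductive cleavage of the N-acyl oxazolidinone attacks the exocyclic carbonyl and should give the primary alcohol without touching the styrene or the alpha-stereocentre, freeing the auxiliary for recovery.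

Step 7
Reactants: 12 (R,E)-2-(3-benzyloxy-4-methoxybenzyl)-4-(4-benzyloxy-3-methoxyphenyl)but-3-en-1-ol
Product: 14 (3R,4R)-3-(4-benzyloxy-3-methoxybenzyl)-4-(3-benzyloxy-4-methoxybenzyl)tetrahydrofuran-2-ol (anomeric mixture), via hydroxy aldehyde 13 (not isolated)
Conditions: Rh(CO)2(acac) (2 mol%), Ph2POMe (10 mol%), CO/H2 (1:1, 40 bar), 4 Å MS, THF, 50 °C
Reagents that add atoms: carbon monoxide, [C-]#[O+]
Why: Ph2POMe exchanges its methoxy group for the C9 hydroxyl of 12 (the sieves take up the methanol), so the substrate becomes the phosphinite ligand and holds Rh–H over the alkene; syn-hydrometalation through the six-membered Rh–P–O9–C9–C8–C8' chelate puts Rh on C8' and H on C7', CO insertion and hydrogenolysis of the acyl give aldehyde 13, and the phosphinite is handed on to the next molecule of 12. The closest known reaction type is the Rh-catalysed branched-selective hydroformylation of homoallylic alcohols, 1,2-disubstituted alkenes included, with a catalytic, reversibly bound phosphinite directing group, which gives gamma-lactols. The only ring closes by 5-exo-trig addition of the C9 hydroxyl to the C9' aldehyde (hemiacetalisation) to give the tetrahydrofuran-2-ol. C8' is controlled by the C8 stereocentre: in a chair-like chelate the C8 benzyl arm and the nascent C7' benzyl arm should both lie equatorial, which corresponds to the trans (8R,8'R) relation, while the anomeric carbon is left uncontrolled because it is removed in step 8. The selectivity needed is regiochemical, C8' over the intrinsically preferred benzylic C7' of the styrene, and it is secured by the O9–P tether, since delivery to C7' would need a seven-membered chelate; the aryl benzyl ethers are inert to Rh under CO/H2.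

Step 8
Reactants: 14 (3R,4R)-3-(4-benzyloxy-3-methoxybenzyl)-4-(3-benzyloxy-4-methoxybenzyl)tetrahydrofuran-2-ol
Product: 15 (2R,3R)-2-(4-benzyloxy-3-methoxybenzyl)-3-(3-benzyloxy-4-methoxybenzyl)butane-1,4-diol
Conditions: DBU (0.2 equiv), MeOH, rt; then NaBH4, 0 °C
Reagents that add atoms: none
Why: A gamma-lactol stands in ring–chain equilibrium with its open hydroxy-aldehyde tautomer, so catalytic DBU can epimerise C8' (alpha to the masked aldehyde) and should drive any cis material into the thermodynamically preferred trans series, and NaBH4 then reduces the lactol through that open form to the 1,4-diol (lactol reduction), C8 being untouched.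

Step 9
Reactants: 15 (2R,3R)-2-(4-benzyloxy-3-methoxybenzyl)-3-(3-benzyloxy-4-methoxybenzyl)butane-1,4-diol
Product: 16 (2R,3R)-2-(4-benzyloxy-3-methoxybenzyl)-3-(3-benzyloxy-4-methoxybenzyl)butane-1,4-diyl dibenzoate
Conditions: BzCl, pyridine, DMAP (cat.), CH2Cl2, 0 °C → rt
Reagents that add atoms: benzoyl chloride, O=C(Cl)c1ccccc1
Why: DMAP-catalysed acylation of the two primary alcohols with benzoyl chloride is a routine esterification, and no other nucleophilic group is present.

Step 10
Reactants: 16 (2R,3R)-2-(4-benzyloxy-3-methoxybenzyl)-3-(3-benzyloxy-4-methoxybenzyl)butane-1,4-diyl dibenzoate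
Product: 17 (2R,3R)-2-(4-hydroxy-3-methoxybenzyl)-3-(3-hydroxy-4-methoxybenzyl)butane-1,4-diyl dibenzoate
Conditions: H2 (1 atm), 10% Pd/C, EtOAc/EtOH, rt
Reagents that add atoms: none
Why: Catalytic hydrogenolysis cleaves the two aryl benzyl ethers at their benzylic C–O bonds, while the primary alkyl benzoates, the aryl methyl ethers and both stereocentres are inert, so the two phenols of the target are released.

**Compound list**

1 | 3-benzyloxy-4-methoxybenzaldehyde (O-benzylisovanillin) | COc1ccc(C=O)cc1OCc1ccccc1 | starting material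
2 | (3-benzyloxy-4-methoxyphenyl)methanol | COc1ccc(CO)cc1OCc1ccccc1 | intermediate
3 | 3-benzyloxy-4-methoxybenzyl bromide | COc1ccc(CBr)cc1OCc1ccccc1 | intermediate
4 | 4-benzyloxy-3-methoxybenzaldehyde (O-benzylvanillin) | COc1cc(C=O)ccc1OCc1ccccc1 | starting material
5 | (2-carboxyethyl)triphenylphosphonium bromide | OC(=O)CC[P+](c1ccccc1)(c1ccccc1)c1ccccc1.[Br-] | starting material
6 | sodium 3-(triphenyl-λ5-phosphanylidene)propanoate (carboxylate ylide) | [Na+].[O-]C(=O)CC=P(c1ccccc1)(c1ccccc1)c1ccccc1 | intermediate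
7 | (E)-4-(4-benzyloxy-3-methoxyphenyl)but-3-enoic acid | COc1cc(/C=C/CC(=O)O)ccc1OCc1ccccc1 | intermediate
8 | (E)-4-(4-benzyloxy-3-methoxyphenyl)but-3-enoic pivalic anhydride | COc1cc(/C=C/CC(=O)OC(=O)C(C)(C)C)ccc1OCc1ccccc1 | intermediate
9 | (R)-4-benzyl-3-[(E)-4-(4-benzyloxy-3-methoxyphenyl)but-3-enoyl]oxazolidin-2-one | COc1cc(/C=C/CC(=O)N2[C@H](Cc3ccccc3)COC2=O)ccc1OCc1ccccc1 | intermediate
10 | sodium Z-dienolate of 9 | COc1cc(/C=C/C=C(\[O-])N2[C@H](Cc3ccccc3)COC2=O)ccc1OCc1ccccc1.[Na+] | intermediate
11 | (R)-4-benzyl-3-[(2R,3E)-2-(3-benzyloxy-4-methoxybenzyl)-4-(4-benzyloxy-3-methoxyphenyl)but-3-enoyl]oxazolidin-2-one | COc1ccc(C[C@@H](C(=O)N2[C@H](Cc3ccccc3)COC2=O)/C=C/c2ccc(OCc3ccccc3)c(OC)c2)cc1OCc1ccccc1 | intermediate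
12 | (R,E)-2-(3-benzyloxy-4-methoxybenzyl)-4-(4-benzyloxy-3-methoxyphenyl)but-3-en-1-ol | COc1ccc(C[C@@H](CO)/C=C/c2ccc(OCc3ccccc3)c(OC)c2)cc1OCc1ccccc1 | intermediate
13 | (2R,3R)-2-(4-benzyloxy-3-methoxybenzyl)-3-(3-benzyloxy-4-methoxybenzyl)-4-hydroxybutanal | COc1ccc(C[C@@H](CO)[C@H](C=O)Cc2ccc(OCc3ccccc3)c(OC)c2)cc1OCc1ccccc1 | intermediate
14 | (3R,4R)-3-(4-benzyloxy-3-methoxybenzyl)-4-(3-benzyloxy-4-methoxybenzyl)tetrahydrofuran-2-ol (anomeric mixture) | COc1ccc(C[C@H]2COC(O)[C@@H]2Cc2ccc(OCc3ccccc3)c(OC)c2)cc1OCc1ccccc1 | intermediate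
15 | (2R,3R)-2-(4-benzyloxy-3-methoxybenzyl)-3-(3-benzyloxy-4-methoxybenzyl)butane-1,4-diol | COc1ccc(C[C@@H](CO)[C@H](CO)Cc2ccc(OCc3ccccc3)c(OC)c2)cc1OCc1ccccc1 | intermediate
16 | (2R,3R)-2-(4-benzyloxy-3-methoxybenzyl)-3-(3-benzyloxy-4-methoxybenzyl)butane-1,4-diyl dibenzoate | COc1ccc(C[C@@H](COC(=O)c2ccccc2)[C@H](COC(=O)c2ccccc2)Cc2ccc(OCc3ccccc3)c(OC)c2)cc1OCc1ccccc1 | intermediate
17 | (2R,3R)-2-(4-hydroxy-3-methoxybenzyl)-3-(3-hydroxy-4-methoxybenzyl)butane-1,4-diyl dibenzoate | COc1ccc(C[C@@H](COC(=O)c2ccccc2)[C@H](COC(=O)c2ccccc2)Cc2ccc(O)c(OC)c2)cc1O | target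

**Step count**

Total: 10 steps. Longest linear sequence: 8 steps (steps 3 to 10, from aldehyde 4); the bromide branch (steps 1 and 2) joins at step 5.

**Steps most likely to fail**

Step 7. The tether may fail to override the benzylic preference of the electron-rich styrene, so that rhodium is delivered to C7' and a six-membered lactol forms. Reversible hydrometalation may also isomerise or hydrogenate the alkene and erode C8. The fallback sets out from alcohol 12 and forms C8'–C9' by radical instead of rhodium chemistry, where the styrene polarity favours the wanted regiochemistry. Silylation with (bromomethyl)chlorodimethylsilane (Et3N, DMAP, CH2Cl2) would give the (bromomethyl)dimethylsilyl ether F1. Bu3SnH/AIBN (benzene, 80 °C, slow addition) would generate the alpha-silyl radical, which should close 6-exo-trig onto C8' and leave the benzylic C7' radical for reduction by the stannane. A chair-like transition state with both benzyl arms equatorial should give the trans 1-oxa-2-silacyclohexane F2. Tamao–Fleming oxidation (H2O2, KF, KHCO3, THF/MeOH) would turn C–Si into C–OH and free O9, which returns to the route at diol 15.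

Step 5. The dienolate may react at its gamma-carbon, the double bond may move into conjugation with the imide, or facial control may be eroded. The fallback sets C8 enzymatically; it sets out from bromide 3 and comes back at alcohol 12. Alkylation of diethyl malonate with 3 (NaH, THF) would give diethyl 2-(3-benzyloxy-4-methoxybenzyl)malonate F3, and LiAlH4 the 2-(3-benzyloxy-4-methoxybenzyl)propane-1,3-diol F4. Desymmetrisation with Burkholderia cepacia lipase and vinyl acetate would give the (R)-monoacetate F5. Mitsunobu reaction with 1-phenyl-1H-tetrazole-5-thiol (PPh3, DIAD) would give the sulfide F6, and oxidation with H2O2 and catalytic (NH4)6Mo7O24 the sulfone F7. Julia–Kocienski olefination with aldehyde 4 (KN(SiMe3)2 added to the premixed partners, DME, −78 °C) would give the (E)-alkene acetate F8, and K2CO3/MeOH would then release alcohol 12.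

Step 8. Equilibration at C8' may be incomplete, or hydride reduction may outpace it, so that the cis (8R,8'S) series is frozen into the diol. The fallback moves the stereochemical correction to the lactone oxidation level, where it is well established for dibenzylbutyrolactones. It sets out from lactol 14: oxidation with Ag2CO3 on Celite (toluene, reflux) would give the (3R,4R)-trans-lactone F9 together with any (3S,4R)-cis-lactone F10. DBU (toluene, rt) would convert F10 into F9, and LiAlH4 (THF, 0 °C) would open F9 to diol 15.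

Further compounds
F1 | step 7 | (R,E)-{[2-(3-benzyloxy-4-methoxybenzyl)-4-(4-benzyloxy-3-methoxyphenyl)but-3-en-1-yl]oxy}(bromomethyl)dimethylsilane | COc1ccc(C[C@@H](CO[Si](C)(C)CBr)/C=C/c2ccc(OCc3ccccc3)c(OC)c2)cc1OCc1ccccc1
F2 | step 7 | (4R,5R)-4-(4-benzyloxy-3-methoxybenzyl)-5-(3-benzyloxy-4-methoxybenzyl)-2,2-dimethyl-1,2-oxasilinane | COc1ccc(C[C@H]2CO[Si](C)(C)C[C@@H]2Cc2ccc(OCc3ccccc3)c(OC)c2)cc1OCc1ccccc1
F3 | step 5 | diethyl 2-(3-benzyloxy-4-methoxybenzyl)malonate | CCOC(=O)C(Cc1ccc(OC)c(OCc2ccccc2)c1)C(=O)OCC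
F4 | step 5 | 2-(3-benzyloxy-4-methoxybenzyl)propane-1,3-diol | OCC(CO)Cc1ccc(OC)c(OCc2ccccc2)c1
F5 | step 5 | (R)-3-(3-benzyloxy-4-methoxyphenyl)-2-(hydroxymethyl)propyl acetate | COc1ccc(C[C@H](CO)COC(C)=O)cc1OCc1ccccc1
F6 | step 5 | (S)-3-(3-benzyloxy-4-methoxyphenyl)-2-{[(1-phenyl-1H-tetrazol-5-yl)sulfanyl]methyl}propyl acetate | COc1ccc(C[C@H](CSc2nnnn2-c2ccccc2)COC(C)=O)cc1OCc1ccccc1
F7 | step 5 | (S)-3-(3-benzyloxy-4-methoxyphenyl)-2-{[(1-phenyl-1H-tetrazol-5-yl)sulfonyl]methyl}propyl acetate | COc1ccc(C[C@H](CS(=O)(=O)c2nnnn2-c2ccccc2)COC(C)=O)cc1OCc1ccccc1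
F8 | step 5 | (R,E)-2-(3-benzyloxy-4-methoxybenzyl)-4-(4-benzyloxy-3-methoxyphenyl)but-3-en-1-yl acetate | COc1ccc(C[C@@H](COC(C)=O)/C=C/c2ccc(OCc3ccccc3)c(OC)c2)cc1OCc1ccccc1
F9 | step 8 | (3R,4R)-3-(4-benzyloxy-3-methoxybenzyl)-4-(3-benzyloxy-4-methoxybenzyl)dihydrofuran-2(3H)-one | COc1ccc(C[C@H]2COC(=O)[C@@H]2Cc2ccc(OCc3ccccc3)c(OC)c2)cc1OCc1ccccc1
F10 | step 8 | (3S,4R)-3-(4-benzyloxy-3-methoxybenzyl)-4-(3-benzyloxy-4-methoxybenzyl)dihydrofuran-2(3H)-one | COc1ccc(C[C@H]2COC(=O)[C@H]2Cc2ccc(OCc3ccccc3)c(OC)c2)cc1OCc1ccccc1
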